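(The readings are simulated from invented constants; noise was put on by code.)

One millimole of partner takes up one millimole of starting material, if the two react one to one. In the dawn flask the partner charge is 25.0% of the starting-material charge. This fraction, partner charge over starting-material charge, is called here the reach, and it is the stoichiometric ratio of the charge.

| flask | starting material | partner | remark | time |
|---|---|---|---|---|
| ash | 1.3 mM | 5 mM | run made earlier |  |
| maple | 12 mM | 5 mM | run made earlier |  |
| winter | 2.5 mM | 5.00 mM |  | 25 h |
| autumn | 5.0 mM | 5.00 mM |  | 25 h |
| midnight | 10 mM | 5.00 mM |  | 25 h |
| dawn | 20 mM | 5.00 mM |  | 25 h |

| run | time / h | target / % | starting material / % |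
|---|---|---|---|
| ash | 1.50 | 24.1 | 42.3 |
| ash | 4.00 | 13.5 | 25.6 |
| ash | 8.00 | 6.0 | 12.2 |
| ash | 12.0 | 2.8 | 5.8 |
| maple | 3.00 | 7.5 | 64.7 |
| maple | 6.00 | 3.5 | 62.6 |
| maple | 10.0 | 1.3 | 60.2 |
| maple | 12.0 | 0 | 59.3 |

(readings scatter by 0.5 percentage points)

- "hardly changes" means that all values lie within two and a half points (for a concentration: within two and a half percent of the largest)
- a reading of starting material is of its free form alone

1. [target] at the end for winter, autumn, midnight, dawn, in this order
2. how that number moves from the first to the last of them (falls, then rises / hardly changes / rises all the way / rises, then falls / falls all the way)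

The maple run tests the reach in two ways. By the charges, a reach of 41.7% leaves 58.3% of the starting material once the partner is used up. By the readings, maple holds 59.3% at 12.0 h. The two part by 1.00 percentage point, with a scatter of 0.5 points. The reading fell by 0.9 points over its last interval, beside a scatter of 0.71 points for the difference of two readings, so the readings do not show that maple is still falling, and the gap stands. In the ash run the reach is 385%, and there the starting material falls to 5.8% at 12.0 h, with no stop in the readings.

The reckoning here goes by the reach and gives a shape, not amounts. Winter has more partner than starting material, so starting material should be the limiting reagent there. Midnight has less partner than starting material, and so has dawn, so partner should be the limiting reagent in both. Autumn charges the two about equally. Target needs both species to stand beside each other, so the row should peak near autumn. Dawn should keep 75.0% of its starting material.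

The forecast gives 0.012 mM, 0.045 mM, 0.005 mM and 2.000 × 10⁻⁴ mM, a row that rises, then falls. Its ground for the peak at equal charges is “second-order tail, so the slowest loss”. It shares the shape with the reckoning here, which offers no amounts to set beside its numbers.

The flask gives 0.0190 mM, 0.0376 mM, 0.0253 mM and 0.0252 mM, a row that rises, then falls. The row turns at a starting-material charge of 4.9 mM, close to the partner charge of 5.00 mM.

    starting material + partner ⇌ target (K = 120 /M, k = 4.05 /M/min)
    starting material + partner ⇌ isomer of the product (K = 23000 /M, k = 1.46 /M/min)
    partner → decomposed reagent (k = 3.20 × 10⁻⁴ /min)

At its reach of 25.0%, the dawn flask was reckoned to keep 75.0% of its starting material, and at 25.0 h it holds 75.4%.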